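Compound numbers are those of the steps and of the compound list below. Rings are lettered A to E from the 3,5-dihydroxyphenoxy end, and each of rings B to E is numbered so that position 1 carries the ether oxygen pointing toward ring A.

## Analysis of the target

Target 34 (C30H22O15) is a linear chain of five benzene rings joined by four diaryl ether oxygens, with eleven free phenolic hydroxyls and no stereocentre, so the whole problem is one of regiochemistry. Ring A is 1,3,5-trioxygenated and rings B to E are 1,2,3,5-tetraoxygenated; the ether bonds are A–O–B1, B6–O–C1, C4–O–D1 and D6–O–E1, and the hydroxyls sit on B2, B4, C2, C6, D2, D4, E2, E4 and E6 besides the two on ring A. Rings B and D are bridged through neighbouring positions (1 and 6), ring C through opposite positions (1 and 4). The synthesis is hard for two reasons: B1, C1, D1 and E1 are each flanked by two oxygen-bearing carbons on very electron-rich rings, the worst case for SNAr or metal-mediated aryl ether formation, and fifteen oxygens of similar character must be told apart. The free polyphenol is easily oxidised, above all in base, and the ring CH positions between two oxygens are strongly nucleophilic, so the hydroxyls are best kept as alkyl ethers to the last step and strong electrophiles kept away. The feature on which the plan rests is the oxygen pattern of ring B: B1 with its aryloxy group and B6 with its oxygen form a two-carbon unit at the oxidation level of an aryloxyacetyl group, and B2–B3 and B4–B5 are two carbon pairs with one oxygen each, that is, two alkoxyalkynes. Because the flanked position 1 of every ring carries the oxygen that comes from the preceding ring, the same mapping holds for rings C, D and E, and each hindered ether can be made as an unhindered O-alkylation before its ring exists.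

## Retrosynthetic reasoning

**34 to 33.** No skeletal bond is cut. Ten of the eleven hydroxyls are carried as alkyl ethers (two methyl ethers on ring A, inherited from 1, and eight ethyl ethers), because these survive ketene, base and Lewis acid chemistry. The last step is therefore one global ether cleavage by a boron trihalide, which leaves diaryl ethers untouched.

**Ring E: 33 to 30 and two molecules of 6.** The E1–E2, E3–E4 and E5–E6 bonds are cut, which reduces ring E to the aryloxyacetyl chloride 30 and two alkoxyalkynes. The forward reaction has to turn 30 into its ketene, add 6 twice with fixed polarity and aromatise. Acid chloride 30 comes from acid 29, and 29 from phenol 27 and 2 by O-alkylation and saponification. The flanked E1–O bond is thus an ordinary alkylation of the D6 hydroxyl.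

**Ring D: 27 to 24 and two molecules of 6.** This is the same cut (D1–D2, D3–D4, D5–D6). What is gained is that the annulation leaves its only free hydroxyl on D6, next to D1, which is exactly where ring E is attached. Acid chloride 24 goes back through acid 23 to phenol 21 and 2.

**Ring C: 21 to 20, 19, then 12, 6 and 16.** Ring C is bridged para, but the annulation puts its free hydroxyl on C6, ortho to C1. The C4 oxygen must therefore be singled out, and this is done by using two different alkynes: 6 enters first and supplies C2–C3 with an ethoxy group, and 16 enters second and supplies C4–C5 with an isopropoxy group. The C6 hydroxyl of 19 is then capped as an ethyl ether (20), and the secondary alkyl ether alone is cleaved to give 21. A silyl ynol ether cleavable by fluoride would be the first thought, but such reagents come from ynolates that carry a carbon substituent, which would end on C5. The unsubstituted alkynyl ether 16 is reachable in one flask from 13 and 14, and a secondary alkyl aryl ether is cleaved by a boron trihalide under conditions that spare methyl and ethyl ethers.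

**12 to 9 and 2.** Acid chloride 12 goes back through acid 11 to phenol 9 and 2. The B6–O–C1 bond, hindered on the ring C side, is formed while C1 is still a methylene carbon.

**Ring B: 9 to 5 and two molecules of 6 (key disconnection).** The B1–B2, B3–B4 and B5–B6 bonds are cut. The cut is made here because B1 is the flanked carbon, and its ether bond to ring A is already present in 5 as a simple aryloxyacetyl unit. The forward reaction delivers both ethoxy groups (B2, B4) and a single free hydroxyl on B6, the site of the next ether. The risk of the route is concentrated in this step.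

**5 to 1 and 2.** Acid chloride 5 comes from acid 4, and 4 from 1 and 2 by O-alkylation and saponification. The precursor of the key step is thus two steps from commercial materials.

## Alternatives that were turned down

**Alternative 1:** Here both ether bonds of ring D (D6–O–E and D1–O–C) are cut and ring D serves as a double electrophile. In the forward step the cationic complex A2, (η5-cyclopentadienyl)(η6-1,2-dichloro-3,5-dimethoxybenzene)ruthenium hexafluorophosphate, is attacked in one flask by two phenoxides in turn. The phenoxide of 2,4,6-trimethoxyphenol A3 attacks first, at the chloride meta to both methoxy groups. The phenoxide of 4-(benzyloxy)-3,5-dimethoxyphenol A4 then attacks at the flanked chloride, giving the ruthenium complex A1 of the CDE triaryl diether; the metal is removed afterwards.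
- For it: π-complexation turns an electron-rich chloroarene into a good SNAr substrate that accepts even the hindered phenoxide of A3 under mild conditions. Three rings are joined in one operation. SNAr on cationic arene–ruthenium complexes is an established reaction class, so on precedent and on convergence this key step is stronger than the annulation chosen here.
- Against it: the order of substitution rests only on the electronic difference between two chlorides on a strongly activated ring, and any crossover gives regioisomeric triaryl ethers that are hard to separate. The second substitution must take place at a carbon flanked on both sides, after the ring has gained a further oxygen donor. The metal is used stoichiometrically and needs a complexation and a decomplexation step. Only rings C to E are joined; A–O–B1 and B6–O–C1 (C1 lying between two methoxy groups) still require a second activated arene or hindered copper couplings.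
- Comparison: the chosen route is linear and longer, but it forms no hindered aryl–oxygen bond at all, needs no stoichiometric noble metal, and fixes its regiochemistry by the polarity of the reacting partners.

**Alternative 2:** Here ring E is cut at E2–E3 and E5–E6, so that E1, E2 and E6 come from the aryloxymalonate A6, dimethyl 2-[2-(benzyloxy)-3,5-dimethoxyphenoxy]propanedioate, and E3 to E5 from dimethyl 3-oxopentanedioate A7. In the forward step a methoxide base makes the enolate of A7 condense twice with A6 (Claisen, then Dieckmann-type closure), and enolisation gives the phloroglucinol diester A5, dimethyl 5-[2-(benzyloxy)-3,5-dimethoxyphenoxy]-2,4,6-trihydroxybenzene-1,3-dicarboxylate.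
- For it: it shares the central idea of the chosen route, since the flanked E1–O bond is made by alkylation before the ring exists. The reagents are cheap and the condensation type is classical, so for ring E alone it is the safer reaction.
- Against it: A6 has an acidic CH between its esters, and once deprotonated it is a poor acylating agent, so the first Claisen step competes with simple salt formation. The two ester groups on E3 and E5 must be removed afterwards by hydrolysis and double decarboxylation. The three hydroxyls of the new ring are not differentiated; that is harmless for the terminal ring E but useless for rings B, C and D, where exactly one oxygen must be free for the next ether.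
- Comparison: this method builds one ring of five and leaves three hindered ethers to classical couplings. The chosen annulation is less secure per step, but it gives a single free hydroxyl at the position of the next ether and can be repeated for every ring.

**Alternative 3:** Here four aryl C–OH bonds (A5, B4, D4, E4) are cut, which leads back to the pentaaryl tetraether A9 bearing seven methoxy groups and no oxygen at those four positions. In the forward step an iridium bipyridine catalyst and a diboron reagent borylate, in each of rings A, B, D and E, the one C–H bond that has no ortho substituent. Oxidation in the same flask converts the four C–B bonds into C–O bonds, giving A8, the heptamethyl ether of 34 with free hydroxyls on A5, B4, D4 and E4.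
- For it: sterically controlled C–H borylation is well established and its selectivity is predictable; ring C has no unhindered C–H and stays untouched. Four oxygens are installed in one operation, and the building blocks for A9 are less oxygenated, cheaper and easier to couple. On precedent and on economy of oxygen installation it is stronger than the chosen route.
- Against it: the step forms no skeletal bond. B1, C1, D1 and E1 of A9 are still flanked on both sides, so the real difficulty is only moved to the assembly of A9. Four borylations on one electron-rich substrate must all go to completion, and incomplete reaction at any one site gives mixtures of closely similar phenols. A8 still needs exhaustive demethylation.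
- Comparison: the chosen route delivers all oxygens of each ring together with the ring and with its ether bond, and so addresses the hindered ethers directly.

Key step: step 3

## Remark

Ethoxyethyne 6 is used as its commercial solution in hexanes. The cyclobutenones 8, 18, 26 and 32 form as racemates, and their single stereocentre is lost on ring opening.

## Route

Step 1
Reactants: 1 3,5-dimethoxyphenol; 2 ethyl bromoacetate
Product: 4 (3,5-dimethoxyphenoxy)acetic acid, via ethyl ester 3 (not isolated)
Conditions: K2CO3, DMF, 50 °C; then 2 M aq NaOH, rt; 1 M HCl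
Reagents that add atoms: sodium hydroxide [Na+].[OH-]
Why: Williamson ether synthesis: the phenoxide of 1 displaces bromide from the primary α-bromo ester 2 (SN2), and hydroxide then saponifies ester 3 in the same flask; the aryl methyl ethers are inert to both.

Step 2
Reactants: 4 (3,5-dimethoxyphenoxy)acetic acid
Product: 5 (3,5-dimethoxyphenoxy)acetyl chloride
Conditions: 1-chloro-N,N,2-trimethylprop-1-en-1-amine (1.0 equiv), CH2Cl2, 0 °C to rt; concentrate, use at once
Reagents that add atoms: 1-chloro-N,N,2-trimethylprop-1-en-1-amine CC(C)=C(Cl)N(C)C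
Why: Acid chloride formation with an α-chloroenamine under neutral conditions, the only by-product being an inert tertiary amide. Oxalyl chloride with DMF is avoided because acylating or formylating species could attack the 1,3,5-trioxygenated ring.

Step 3
Reactants: 5 (3,5-dimethoxyphenoxy)acetyl chloride; 6 ethoxyethyne (two molecules are incorporated)
Product: 9 2-(3,5-dimethoxyphenoxy)-3,5-diethoxyphenol, via aryloxyketene 7 (not isolated), via cyclobutenone 8 (not isolated)
Conditions: 6 (5 equiv), Et3N (1.1 equiv, slow addition), PhMe, 0 °C to rt; filter off Et3N·HCl under Ar; sealed tube, 80 °C; 1 M HCl wash, then K2CO3, MeOH, rt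
Reagents that add atoms: none
Why: Proposed new method: Et3N removes HCl from 5 to give aryloxyketene 7, whose electrophilic carbonyl carbon (B6) bonds to the unsubstituted, nucleophilic carbon of 6 while the ketene α-carbon (B1) bonds to the ethoxy-bearing carbon, a (2+2) cycloaddition that gives racemic cyclobutenone 8 and forms B1–B2 (and, temporarily, B6–B3). At 80 °C 8 should undergo conrotatory 4π ring opening, which breaks the original B1–B6 bond and turns the aryloxy donor outward, so that the vinylketene has hydrogen on the inside of its terminus. This vinylketene adds a second molecule of 6 with the same polarity (B5–B6 and B3–B4), the new 4-vinylcyclobutenone opens again (B6–B3 is broken), and the dienylketene closes ring B by disrotatory 6π electrocyclisation that re-forms B1–B6; tautomerisation of the cyclohexadienone gives the phenol with its hydroxyl on B6. The closest known reaction types are the (2+2) cycloaddition of ketenes with alkoxyalkynes to 3-alkoxycyclobutenones and the Danheiser benzannulation of cyclobutenones with heteroatom-substituted alkynes; what is new is their combination in one flask starting from an aryloxyketene. No stereocentre remains. The step needs regiocontrol in both cycloadditions, and the polarity of the ketene (electrophilic at the carbonyl carbon) and of the ynol ether (nucleophilic at its CH carbon) secures it, placing ethoxy on B2 and B4 and aryloxy on B1. It also needs the ketene to meet the alkyne before it meets itself or the product phenol; slow addition of base, an excess of 6 and the temperature gap between the two stages (cycloaddition at 0 °C, ring opening only on heating) provide this, the salt is removed before heating, and the temperature is held at 80 °C because 6 loses ethene at higher temperature. The acidic and then basic work-up should return any product phenol that was O-vinylated by 6 or O-acylated by a ketene intermediate.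

Step 4
Reactants: 9 2-(3,5-dimethoxyphenoxy)-3,5-diethoxyphenol; 2 ethyl bromoacetate
Product: 11 [2-(3,5-dimethoxyphenoxy)-3,5-diethoxyphenoxy]acetic acid, via ethyl ester 10 (not isolated)
Conditions: K2CO3, DMF, 50 °C; then 2 M aq NaOH, rt; 1 M HCl
Reagents that add atoms: sodium hydroxide [Na+].[OH-]
Why: Williamson ether synthesis and saponification as in step 1; the B6 hydroxyl has only one ortho substituent and meets a primary halide, so the bond that will become the hindered B6–O–C1 ether forms without steric penalty.

Step 5
Reactants: 11 [2-(3,5-dimethoxyphenoxy)-3,5-diethoxyphenoxy]acetic acid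
Product: 12 [2-(3,5-dimethoxyphenoxy)-3,5-diethoxyphenoxy]acetyl chloride
Conditions: 1-chloro-N,N,2-trimethylprop-1-en-1-amine (1.0 equiv), CH2Cl2, 0 °C to rt; concentrate, use at once
Reagents that add atoms: 1-chloro-N,N,2-trimethylprop-1-en-1-amine CC(C)=C(Cl)N(C)C
Why: Neutral acid chloride formation as in step 2; the absence of acid and of Lewis acids keeps the acid chloride from cyclising onto the activated B5 position.

Step 6
Reactants: 13 propan-2-ol; 14 trichloroethene
Product: 16 2-(ethynyloxy)propane (isopropoxyethyne), via dichlorovinyl ether 15 (not isolated)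
Conditions: KH, THF, 0 °C; 14, −50 °C to rt; then n-BuLi (2.4 equiv), −78 to −40 °C; H2O, −78 °C; fractional distillation, used as a titrated solution
Reagents that add atoms: none
Why: Alkynyl ether synthesis from trichloroethene: the alkoxide adds to dichloroethyne formed in the flask to give the (E)-dichlorovinyl ether 15, n-BuLi eliminates HCl and exchanges the remaining chlorine for lithium, and protonation of the lithium acetylide gives 16.

Step 7
Reactants: 12 [2-(3,5-dimethoxyphenoxy)-3,5-diethoxyphenoxy]acetyl chloride; 6 ethoxyethyne; 16 2-(ethynyloxy)propane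
Product: 19 2-[2-(3,5-dimethoxyphenoxy)-3,5-diethoxyphenoxy]-3-ethoxy-5-(propan-2-yloxy)phenol, via aryloxyketene 17 (not isolated), via cyclobutenone 18 (not isolated)
Conditions: 6 (2 equiv), Et3N (1.1 equiv, slow addition), PhMe, 0 °C to rt; filter, evaporate excess 6; then 16 (4 equiv), PhMe, sealed tube, 80 °C; 1 M HCl wash, then K2CO3, MeOH, rt
Reagents that add atoms: none
Why: Proposed new method: the sequence of step 3 is run with two alkynes; ketene 17 and 6 give cyclobutenone 18 by (2+2) cycloaddition at room temperature, where 18 does not yet open, so excess 6 can be evaporated, and on heating the vinylketene from 18 takes up 16 with the same polarity before 4π opening and 6π electrocyclisation close ring C with isopropoxy on C4, ethoxy on C2 and the free hydroxyl on C6. The closest known reaction types are the ketene–alkoxyalkyne (2+2) cycloaddition and the Danheiser benzannulation of cyclobutenones with alkoxyalkynes.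

Step 8
Reactants: 19 2-[2-(3,5-dimethoxyphenoxy)-3,5-diethoxyphenoxy]-3-ethoxy-5-(propan-2-yloxy)phenol
Product: 20 2-[2-(3,5-dimethoxyphenoxy)-3,5-diethoxyphenoxy]-1,3-diethoxy-5-(propan-2-yloxy)benzene
Conditions: EtI, K2CO3, DMF, 50 °C
Reagents that add atoms: iodoethane CCI
Why: Williamson O-ethylation of the only free phenol (C6), which makes C2 and C6 equivalent and leaves the C4 oxygen as the one secondary alkyl ether.

Step 9
Reactants: 20 2-[2-(3,5-dimethoxyphenoxy)-3,5-diethoxyphenoxy]-1,3-diethoxy-5-(propan-2-yloxy)benzene
Product: 21 4-[2-(3,5-dimethoxyphenoxy)-3,5-diethoxyphenoxy]-3,5-diethoxyphenol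
Conditions: BCl3 (2.5 equiv), CH2Cl2, −78 to 0 °C; MeOH, then H2O
Reagents that add atoms: none
Why: Selective Lewis acid cleavage of a secondary alkyl aryl ether: after coordination of BCl3 the isopropyl–oxygen bond breaks through an ionising pathway far faster than the methyl and ethyl ethers, which need SN2 attack by chloride; the isopropoxy group is also the least hindered, having no ortho substituent.

Step 10
Reactants: 21 4-[2-(3,5-dimethoxyphenoxy)-3,5-diethoxyphenoxy]-3,5-diethoxyphenol; 2 ethyl bromoacetate
Product: 23 {4-[2-(3,5-dimethoxyphenoxy)-3,5-diethoxyphenoxy]-3,5-diethoxyphenoxy}acetic acid, via ethyl ester 22 (not isolated)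
Conditions: K2CO3, DMF, 50 °C; then 2 M aq NaOH, rt; 1 M HCl
Reagents that add atoms: sodium hydroxide [Na+].[OH-]
Why: Williamson ether synthesis and saponification as in step 1; the C4 hydroxyl has two ortho hydrogens and is the most accessible phenol of the route.

Step 11
Reactants: 23 {4-[2-(3,5-dimethoxyphenoxy)-3,5-diethoxyphenoxy]-3,5-diethoxyphenoxy}acetic acid
Product: 24 {4-[2-(3,5-dimethoxyphenoxy)-3,5-diethoxyphenoxy]-3,5-diethoxyphenoxy}acetyl chloride
Conditions: 1-chloro-N,N,2-trimethylprop-1-en-1-amine (1.0 equiv), CH2Cl2, 0 °C to rt; concentrate, use at once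
Reagents that add atoms: 1-chloro-N,N,2-trimethylprop-1-en-1-amine CC(C)=C(Cl)N(C)C
Why: Neutral acid chloride formation as in step 2, chosen again because three electron-rich rings are now present.

Step 12
Reactants: 24 {4-[2-(3,5-dimethoxyphenoxy)-3,5-diethoxyphenoxy]-3,5-diethoxyphenoxy}acetyl chloride; 6 ethoxyethyne (two molecules are incorporated)
Product: 27 2-{4-[2-(3,5-dimethoxyphenoxy)-3,5-diethoxyphenoxy]-3,5-diethoxyphenoxy}-3,5-diethoxyphenol, via aryloxyketene 25 (not isolated), via cyclobutenone 26 (not isolated)
Conditions: 6 (5 equiv), Et3N (1.1 equiv, slow addition), PhMe, 0 °C to rt; filter off Et3N·HCl under Ar; sealed tube, 80 °C; 1 M HCl wash, then K2CO3, MeOH, rt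
Reagents that add atoms: none
Why: Proposed new method: as in step 3, ketene 25 and two molecules of 6 should close ring D through cyclobutenone 26, 4π opening, a second (2+2) cycloaddition and 6π electrocyclisation, placing aryloxy on D1, ethoxy on D2 and D4 and the hydroxyl on D6, next to D1 as the ortho bridge of ring D requires. The closest known reaction types are the ketene–alkoxyalkyne (2+2) cycloaddition and the Danheiser benzannulation.

Step 13
Reactants: 27 2-{4-[2-(3,5-dimethoxyphenoxy)-3,5-diethoxyphenoxy]-3,5-diethoxyphenoxy}-3,5-diethoxyphenol; 2 ethyl bromoacetate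
Product: 29 (2-{4-[2-(3,5-dimethoxyphenoxy)-3,5-diethoxyphenoxy]-3,5-diethoxyphenoxy}-3,5-diethoxyphenoxy)acetic acid, via ethyl ester 28 (not isolated)
Conditions: K2CO3, DMF, 50 °C; then 2 M aq NaOH, rt; 1 M HCl
Reagents that add atoms: sodium hydroxide [Na+].[OH-]
Why: Williamson ether synthesis and saponification as in step 4; the D6 hydroxyl is alkylated by a primary halide, so the later flanked E1–O bond is made without a hindered coupling.

Step 14
Reactants: 29 (2-{4-[2-(3,5-dimethoxyphenoxy)-3,5-diethoxyphenoxy]-3,5-diethoxyphenoxy}-3,5-diethoxyphenoxy)acetic acid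
Product: 30 (2-{4-[2-(3,5-dimethoxyphenoxy)-3,5-diethoxyphenoxy]-3,5-diethoxyphenoxy}-3,5-diethoxyphenoxy)acetyl chloride
Conditions: 1-chloro-N,N,2-trimethylprop-1-en-1-amine (1.0 equiv), CH2Cl2, 0 °C to rt; concentrate, use at once
Reagents that add atoms: 1-chloro-N,N,2-trimethylprop-1-en-1-amine CC(C)=C(Cl)N(C)C
Why: Neutral acid chloride formation as in step 2.

Step 15
Reactants: 30 (2-{4-[2-(3,5-dimethoxyphenoxy)-3,5-diethoxyphenoxy]-3,5-diethoxyphenoxy}-3,5-diethoxyphenoxy)acetyl chloride; 6 ethoxyethyne (two molecules are incorporated)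
Product: 33 2-(2-{4-[2-(3,5-dimethoxyphenoxy)-3,5-diethoxyphenoxy]-3,5-diethoxyphenoxy}-3,5-diethoxyphenoxy)-3,5-diethoxyphenol, via aryloxyketene 31 (not isolated), via cyclobutenone 32 (not isolated)
Conditions: 6 (5 equiv), Et3N (1.1 equiv, slow addition), PhMe, 0 °C to rt; filter off Et3N·HCl under Ar; sealed tube, 80 °C; 1 M HCl wash, then K2CO3, MeOH, rt
Reagents that add atoms: none
Why: Proposed new method: as in step 3, ketene 31 and two molecules of 6 should close ring E through cyclobutenone 32, 4π opening, a second (2+2) cycloaddition and 6π electrocyclisation, placing aryloxy on E1, ethoxy on E2 and E4 and the hydroxyl on E6. The closest known reaction types are the ketene–alkoxyalkyne (2+2) cycloaddition and the Danheiser benzannulation.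

Step 16
Reactants: 33 2-(2-{4-[2-(3,5-dimethoxyphenoxy)-3,5-diethoxyphenoxy]-3,5-diethoxyphenoxy}-3,5-diethoxyphenoxy)-3,5-diethoxyphenol
Product: 34 2-(2-{4-[2-(3,5-dihydroxyphenoxy)-3,5-dihydroxyphenoxy]-3,5-dihydroxyphenoxy}-3,5-dihydroxyphenoxy)benzene-1,3,5-triol
Conditions: BBr3 (30 equiv), CH2Cl2, −78 °C to rt, Ar; MeOH at −78 °C, then H2O; chromatography under Ar
Reagents that add atoms: none
Why: Lewis acid ether cleavage: BBr3 coordinates each alkyl aryl ether oxygen and bromide removes the methyl or ethyl group by SN2, while the diaryl ether bonds are inert because an aryl carbon can neither be displaced nor ionise. Exclusion of air and a cold quench should protect the oxidation-prone polyphenol.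

## Compound list

1 | 3,5-dimethoxyphenol | COc1cc(O)cc(OC)c1 | starting material
2 | ethyl bromoacetate | CCOC(=O)CBr | starting material
3 | ethyl (3,5-dimethoxyphenoxy)acetate | CCOC(=O)COc1cc(OC)cc(OC)c1 | intermediate
4 | (3,5-dimethoxyphenoxy)acetic acid | OC(=O)COc1cc(OC)cc(OC)c1 | intermediate
5 | (3,5-dimethoxyphenoxy)acetyl chloride | ClC(=O)COc1cc(OC)cc(OC)c1 | intermediate
6 | ethoxyethyne | CCOC#C | starting material
7 | 2-(3,5-dimethoxyphenoxy)ethen-1-one (aryloxyketene) | O=C=COc1cc(OC)cc(OC)c1 | intermediate
8 | rac-4-(3,5-dimethoxyphenoxy)-3-ethoxycyclobut-2-en-1-one | CCOC1=CC(=O)C1Oc1cc(OC)cc(OC)c1 | intermediate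
9 | 2-(3,5-dimethoxyphenoxy)-3,5-diethoxyphenol | CCOc1cc(O)c(Oc2cc(OC)cc(OC)c2)c(OCC)c1 | intermediate
10 | ethyl [2-(3,5-dimethoxyphenoxy)-3,5-diethoxyphenoxy]acetate | CCOC(=O)COc1cc(OCC)cc(OCC)c1Oc1cc(OC)cc(OC)c1 | intermediate
11 | [2-(3,5-dimethoxyphenoxy)-3,5-diethoxyphenoxy]acetic acid | OC(=O)COc1cc(OCC)cc(OCC)c1Oc1cc(OC)cc(OC)c1 | intermediate
12 | [2-(3,5-dimethoxyphenoxy)-3,5-diethoxyphenoxy]acetyl chloride | ClC(=O)COc1cc(OCC)cc(OCC)c1Oc1cc(OC)cc(OC)c1 | intermediate
13 | propan-2-ol | CC(C)O | starting material
14 | trichloroethene | ClC=C(Cl)Cl | starting material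
15 | (E)-1,2-dichloro-1-(propan-2-yloxy)ethene | Cl/C(OC(C)C)=C/Cl | intermediate
16 | 2-(ethynyloxy)propane (isopropoxyethyne) | CC(C)OC#C | intermediate
17 | 2-[2-(3,5-dimethoxyphenoxy)-3,5-diethoxyphenoxy]ethen-1-one (aryloxyketene) | O=C=COc1cc(OCC)cc(OCC)c1Oc1cc(OC)cc(OC)c1 | intermediate
18 | rac-4-[2-(3,5-dimethoxyphenoxy)-3,5-diethoxyphenoxy]-3-ethoxycyclobut-2-en-1-one | CCOC1=CC(=O)C1Oc1cc(OCC)cc(OCC)c1Oc1cc(OC)cc(OC)c1 | intermediate
19 | 2-[2-(3,5-dimethoxyphenoxy)-3,5-diethoxyphenoxy]-3-ethoxy-5-(propan-2-yloxy)phenol | CCOc1cc(OC(C)C)cc(O)c1Oc1cc(OCC)cc(OCC)c1Oc1cc(OC)cc(OC)c1 | intermediate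
20 | 2-[2-(3,5-dimethoxyphenoxy)-3,5-diethoxyphenoxy]-1,3-diethoxy-5-(propan-2-yloxy)benzene | CCOc1cc(OC(C)C)cc(OCC)c1Oc1cc(OCC)cc(OCC)c1Oc1cc(OC)cc(OC)c1 | intermediate
21 | 4-[2-(3,5-dimethoxyphenoxy)-3,5-diethoxyphenoxy]-3,5-diethoxyphenol | CCOc1cc(O)cc(OCC)c1Oc1cc(OCC)cc(OCC)c1Oc1cc(OC)cc(OC)c1 | intermediate
22 | ethyl {4-[2-(3,5-dimethoxyphenoxy)-3,5-diethoxyphenoxy]-3,5-diethoxyphenoxy}acetate | CCOC(=O)COc1cc(OCC)c(Oc2cc(OCC)cc(OCC)c2Oc2cc(OC)cc(OC)c2)c(OCC)c1 | intermediate
23 | {4-[2-(3,5-dimethoxyphenoxy)-3,5-diethoxyphenoxy]-3,5-diethoxyphenoxy}acetic acid | OC(=O)COc1cc(OCC)c(Oc2cc(OCC)cc(OCC)c2Oc2cc(OC)cc(OC)c2)c(OCC)c1 | intermediate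
24 | {4-[2-(3,5-dimethoxyphenoxy)-3,5-diethoxyphenoxy]-3,5-diethoxyphenoxy}acetyl chloride | ClC(=O)COc1cc(OCC)c(Oc2cc(OCC)cc(OCC)c2Oc2cc(OC)cc(OC)c2)c(OCC)c1 | intermediate
25 | 2-{4-[2-(3,5-dimethoxyphenoxy)-3,5-diethoxyphenoxy]-3,5-diethoxyphenoxy}ethen-1-one (aryloxyketene) | O=C=COc1cc(OCC)c(Oc2cc(OCC)cc(OCC)c2Oc2cc(OC)cc(OC)c2)c(OCC)c1 | intermediate
26 | rac-4-{4-[2-(3,5-dimethoxyphenoxy)-3,5-diethoxyphenoxy]-3,5-diethoxyphenoxy}-3-ethoxycyclobut-2-en-1-one | CCOC1=CC(=O)C1Oc1cc(OCC)c(Oc2cc(OCC)cc(OCC)c2Oc2cc(OC)cc(OC)c2)c(OCC)c1 | intermediate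
27 | 2-{4-[2-(3,5-dimethoxyphenoxy)-3,5-diethoxyphenoxy]-3,5-diethoxyphenoxy}-3,5-diethoxyphenol | CCOc1cc(O)c(Oc2cc(OCC)c(Oc3cc(OCC)cc(OCC)c3Oc3cc(OC)cc(OC)c3)c(OCC)c2)c(OCC)c1 | intermediate
28 | ethyl (2-{4-[2-(3,5-dimethoxyphenoxy)-3,5-diethoxyphenoxy]-3,5-diethoxyphenoxy}-3,5-diethoxyphenoxy)acetate | CCOC(=O)COc1cc(OCC)cc(OCC)c1Oc1cc(OCC)c(Oc2cc(OCC)cc(OCC)c2Oc2cc(OC)cc(OC)c2)c(OCC)c1 | intermediate
29 | (2-{4-[2-(3,5-dimethoxyphenoxy)-3,5-diethoxyphenoxy]-3,5-diethoxyphenoxy}-3,5-diethoxyphenoxy)acetic acid | OC(=O)COc1cc(OCC)cc(OCC)c1Oc1cc(OCC)c(Oc2cc(OCC)cc(OCC)c2Oc2cc(OC)cc(OC)c2)c(OCC)c1 | intermediate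
30 | (2-{4-[2-(3,5-dimethoxyphenoxy)-3,5-diethoxyphenoxy]-3,5-diethoxyphenoxy}-3,5-diethoxyphenoxy)acetyl chloride | ClC(=O)COc1cc(OCC)cc(OCC)c1Oc1cc(OCC)c(Oc2cc(OCC)cc(OCC)c2Oc2cc(OC)cc(OC)c2)c(OCC)c1 | intermediate
31 | 2-(2-{4-[2-(3,5-dimethoxyphenoxy)-3,5-diethoxyphenoxy]-3,5-diethoxyphenoxy}-3,5-diethoxyphenoxy)ethen-1-one (aryloxyketene) | O=C=COc1cc(OCC)cc(OCC)c1Oc1cc(OCC)c(Oc2cc(OCC)cc(OCC)c2Oc2cc(OC)cc(OC)c2)c(OCC)c1 | intermediate
32 | rac-4-(2-{4-[2-(3,5-dimethoxyphenoxy)-3,5-diethoxyphenoxy]-3,5-diethoxyphenoxy}-3,5-diethoxyphenoxy)-3-ethoxycyclobut-2-en-1-one | CCOC1=CC(=O)C1Oc1cc(OCC)cc(OCC)c1Oc1cc(OCC)c(Oc2cc(OCC)cc(OCC)c2Oc2cc(OC)cc(OC)c2)c(OCC)c1 | intermediate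
33 | 2-(2-{4-[2-(3,5-dimethoxyphenoxy)-3,5-diethoxyphenoxy]-3,5-diethoxyphenoxy}-3,5-diethoxyphenoxy)-3,5-diethoxyphenol | CCOc1cc(O)c(Oc2cc(OCC)cc(OCC)c2Oc2cc(OCC)c(Oc3cc(OCC)cc(OCC)c3Oc3cc(OC)cc(OC)c3)c(OCC)c2)c(OCC)c1 | intermediate
34 | 2-(2-{4-[2-(3,5-dihydroxyphenoxy)-3,5-dihydroxyphenoxy]-3,5-dihydroxyphenoxy}-3,5-dihydroxyphenoxy)benzene-1,3,5-triol (CNP0018313.0) | Oc1cc(O)cc(Oc2c(O)cc(O)cc2Oc2c(O)cc(Oc3c(O)cc(O)cc3Oc3c(O)cc(O)cc3O)cc2O)c1 | target

## Step count and least certain steps

Total: 16 steps. Longest linear sequence: 15 steps from 1 (steps 1 to 5 and 7 to 16); step 6 is a one-step side branch. Steps 3, 7, 12 and 15 are the same unprecedented annulation; the three riskiest of them are discussed first, followed by steps 9 and 16.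

**Step 3 (key step).** The ketene may dimerise or oligomerise before it reaches the alkyne. The ring opening of 8 may need a temperature at which 6 already fragments to ketene and ethene. The vinylketene may be intercepted by the product phenol. Any of these would drain material before ring B closes.
Fallback (known chemistry, from 1 back to 9): commercial 3,5-dihydroxybenzaldehyde is ethylated (EtI, K2CO3, DMF) to 3,5-diethoxybenzaldehyde F1. Bromination with NBS in MeCN, directed between the formyl group and one ethoxy group, gives 2-bromo-3,5-diethoxybenzaldehyde F2. An Ullmann ether synthesis of 1 with F2 (CuI, picolinic acid, K3PO4, DMSO, 100 °C), helped by the ortho formyl group, gives 2-(3,5-dimethoxyphenoxy)-3,5-diethoxybenzaldehyde F3. Baeyer–Villiger oxidation with mCPBA gives 2-(3,5-dimethoxyphenoxy)-3,5-diethoxyphenyl formate F4, and methanolysis (K2CO3, MeOH) rejoins the route at 9.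

**Step 7.** Scrambling of the two alkynes is the main danger. Residual 6 may be carried into the hot stage, or 16 may lose propene on heating, since a secondary alkynyl ether fragments more easily than 6; either leads to a mixture of ethers on C4. With only a small excess of 6 in the first stage, ketene dimerisation also competes more strongly.
Fallback (known chemistry, from 9 back to 21, bypassing steps 7 to 9): commercial 4-bromo-3,5-dihydroxybenzoic acid is ethylated three times (EtI, K2CO3, DMF) to ethyl 4-bromo-3,5-diethoxybenzoate F5. Reduction with i-Bu2AlH gives (4-bromo-3,5-diethoxyphenyl)methanol F6, and MnO2 oxidation gives 4-bromo-3,5-diethoxybenzaldehyde F7. An Ullmann ether synthesis of 9 with F7 (CuI, picolinic acid, K3PO4, DMSO, 110 °C) gives 4-[2-(3,5-dimethoxyphenoxy)-3,5-diethoxyphenoxy]-3,5-diethoxybenzaldehyde F8; this is the doubly flanked coupling that the main route avoids, accepted here only as a fallback and helped by the para formyl group. Baeyer–Villiger oxidation (mCPBA) gives 4-[2-(3,5-dimethoxyphenoxy)-3,5-diethoxyphenoxy]-3,5-diethoxyphenyl formate F9, and methanolysis gives 21.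

**Step 15.** The substrate is the largest and its ketene oxygen sits next to a bulky aryloxy group. Slower ketene formation and cycloaddition give more time for ketene loss, and four electron-rich rings offer more sites for stray acylation. Step 12 carries the same kind of risk on a less hindered oxygen.
Fallback (known chemistry, from 27 back to 33): an Ullmann ether synthesis of 27 with 2-bromo-3,5-diethoxybenzaldehyde F2 (made as in the fallback for step 3; CuI, picolinic acid, K3PO4, DMSO, 110 °C) gives 2-(2-{4-[2-(3,5-dimethoxyphenoxy)-3,5-diethoxyphenoxy]-3,5-diethoxyphenoxy}-3,5-diethoxyphenoxy)-3,5-diethoxybenzaldehyde F10. Baeyer–Villiger oxidation (mCPBA) gives the corresponding aryl formate, 2-(2-{4-[2-(3,5-dimethoxyphenoxy)-3,5-diethoxyphenoxy]-3,5-diethoxyphenoxy}-3,5-diethoxyphenoxy)-3,5-diethoxyphenyl formate F11, and methanolysis gives 33.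

**Step 9.** Selectivity may be lost: boron chelated between an ethoxy oxygen and the neighbouring aryloxy oxygen may cleave an ethyl ether as well, and the isopropyl cation may alkylate one of the electron-rich rings instead of being captured by chloride.
Fallback (from 12 back to 21, changing the masking group so that no Lewis acid is needed): 2-(trimethylsilyl)ethanol and 14 are converted as in step 6 into [2-(trimethylsilyl)ethoxy]ethyne F12. Used in place of 16 under the conditions of step 7, it should give 2-[2-(3,5-dimethoxyphenoxy)-3,5-diethoxyphenoxy]-3-ethoxy-5-[2-(trimethylsilyl)ethoxy]phenol F13. Ethylation as in step 8 gives {2-[4-[2-(3,5-dimethoxyphenoxy)-3,5-diethoxyphenoxy]-3,5-diethoxyphenoxy]ethyl}trimethylsilane F14. Fluoride (CsF, DMF, 90 °C) then triggers β-elimination of the silylethyl group and frees the C4 phenol, giving 21.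

**Step 16.** Cleavage of the eight ethyl ethers may stop short, since ethyl is slower than methyl and each phenoxyboron group formed makes its ring less basic. The free polyphenol may also be oxidised or lost during isolation from boron residues.
Fallback (from 33 back to 34, changing both the cleavage mechanism and the mode of isolation): 33 is dealkylated with AlCl3 in ethanethiol and CH2Cl2, where the thiol acts as a soft nucleophile on each aluminium-activated ether. The crude polyphenol is acetylated at once (Ac2O, pyridine) to the undecaacetate of 34 F15, which is stable to air and can be purified by chromatography or crystallisation. Deacetylation with catalytic NaOMe in MeOH under Ar, followed by neutralisation with an acidic resin, gives 34.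

## Further compounds

F1 | step 3 | 3,5-diethoxybenzaldehyde | CCOc1cc(C=O)cc(OCC)c1
F2 | step 3 | 2-bromo-3,5-diethoxybenzaldehyde | CCOc1cc(OCC)c(Br)c(C=O)c1
F3 | step 3 | 2-(3,5-dimethoxyphenoxy)-3,5-diethoxybenzaldehyde | CCOc1cc(OCC)c(Oc2cc(OC)cc(OC)c2)c(C=O)c1
F4 | step 3 | 2-(3,5-dimethoxyphenoxy)-3,5-diethoxyphenyl formate | CCOc1cc(OCC)c(Oc2cc(OC)cc(OC)c2)c(OC=O)c1
F5 | step 7 | ethyl 4-bromo-3,5-diethoxybenzoate | CCOC(=O)c1cc(OCC)c(Br)c(OCC)c1
F6 | step 7 | (4-bromo-3,5-diethoxyphenyl)methanol | CCOc1cc(CO)cc(OCC)c1Br
F7 | step 7 | 4-bromo-3,5-diethoxybenzaldehyde | CCOc1cc(C=O)cc(OCC)c1Br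
F8 | step 7 | 4-[2-(3,5-dimethoxyphenoxy)-3,5-diethoxyphenoxy]-3,5-diethoxybenzaldehyde | CCOc1cc(C=O)cc(OCC)c1Oc1cc(OCC)cc(OCC)c1Oc1cc(OC)cc(OC)c1
F9 | step 7 | 4-[2-(3,5-dimethoxyphenoxy)-3,5-diethoxyphenoxy]-3,5-diethoxyphenyl formate | CCOc1cc(OC=O)cc(OCC)c1Oc1cc(OCC)cc(OCC)c1Oc1cc(OC)cc(OC)c1
F10 | step 15 | 2-(2-{4-[2-(3,5-dimethoxyphenoxy)-3,5-diethoxyphenoxy]-3,5-diethoxyphenoxy}-3,5-diethoxyphenoxy)-3,5-diethoxybenzaldehyde | CCOc1cc(OCC)c(Oc2cc(OCC)cc(OCC)c2Oc2cc(OCC)c(Oc3cc(OCC)cc(OCC)c3Oc3cc(OC)cc(OC)c3)c(OCC)c2)c(C=O)c1
F11 | step 15 | 2-(2-{4-[2-(3,5-dimethoxyphenoxy)-3,5-diethoxyphenoxy]-3,5-diethoxyphenoxy}-3,5-diethoxyphenoxy)-3,5-diethoxyphenyl formate | CCOc1cc(OCC)c(Oc2cc(OCC)cc(OCC)c2Oc2cc(OCC)c(Oc3cc(OCC)cc(OCC)c3Oc3cc(OC)cc(OC)c3)c(OCC)c2)c(OC=O)c1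
F12 | step 9 | [2-(trimethylsilyl)ethoxy]ethyne | C#COCC[Si](C)(C)C
F13 | step 9 | 2-[2-(3,5-dimethoxyphenoxy)-3,5-diethoxyphenoxy]-3-ethoxy-5-[2-(trimethylsilyl)ethoxy]phenol | CCOc1cc(OCC[Si](C)(C)C)cc(O)c1Oc1cc(OCC)cc(OCC)c1Oc1cc(OC)cc(OC)c1
F14 | step 9 | {2-[4-[2-(3,5-dimethoxyphenoxy)-3,5-diethoxyphenoxy]-3,5-diethoxyphenoxy]ethyl}trimethylsilane | CCOc1cc(OCC[Si](C)(C)C)cc(OCC)c1Oc1cc(OCC)cc(OCC)c1Oc1cc(OC)cc(OC)c1
F15 | step 16 | undecaacetate of 34 (all eleven hydroxyls as acetates) | CC(=O)Oc1cc(OC(C)=O)cc(Oc2c(OC(C)=O)cc(OC(C)=O)cc2Oc2c(OC(C)=O)cc(Oc3c(OC(C)=O)cc(OC(C)=O)cc3Oc3c(OC(C)=O)cc(OC(C)=O)cc3OC(C)=O)cc2OC(C)=O)c1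
A1 | alternative 1 | (η5-cyclopentadienyl)ruthenium hexafluorophosphate complex, bound to ring D, of 2-[4-(benzyloxy)-3,5-dimethoxyphenoxy]-1,5-dimethoxy-3-(2,4,6-trimethoxyphenoxy)benzene | COc1cc(OC)c(Oc2cc(OC)c(OCc3ccccc3)c(OC)c2)c(Oc2c(OC)cc(OC)cc2OC)c1.[cH-]1cccc1.[Ru+2].F[P-](F)(F)(F)(F)F
A2 | alternative 1 | (η5-cyclopentadienyl)(η6-1,2-dichloro-3,5-dimethoxybenzene)ruthenium hexafluorophosphate | COc1cc(OC)c(Cl)c(Cl)c1.[cH-]1cccc1.[Ru+2].F[P-](F)(F)(F)(F)F
A3 | alternative 1 | 2,4,6-trimethoxyphenol | COc1cc(OC)c(O)c(OC)c1
A4 | alternative 1 | 4-(benzyloxy)-3,5-dimethoxyphenol | COc1cc(O)cc(OC)c1OCc1ccccc1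
A5 | alternative 2 | dimethyl 5-[2-(benzyloxy)-3,5-dimethoxyphenoxy]-2,4,6-trihydroxybenzene-1,3-dicarboxylate | COC(=O)c1c(O)c(Oc2cc(OC)cc(OC)c2OCc2ccccc2)c(O)c(C(=O)OC)c1O
A6 | alternative 2 | dimethyl 2-[2-(benzyloxy)-3,5-dimethoxyphenoxy]propanedioate | COC(=O)C(Oc1cc(OC)cc(OC)c1OCc1ccccc1)C(=O)OC
A7 | alternative 2 | dimethyl 3-oxopentanedioate | COC(=O)CC(=O)CC(=O)OC
A8 | alternative 3 | heptamethyl ether of 34 (methyl on the A3, B2, C2, C6, D2, E2 and E6 oxygens) with free hydroxyls on A5, B4, D4 and E4 | COc1cc(O)cc(Oc2c(OC)cc(O)cc2Oc2c(OC)cc(Oc3c(OC)cc(O)cc3Oc3c(OC)cc(O)cc3OC)cc2OC)c1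
A9 | alternative 3 | pentaaryl tetraether with the seven methoxy groups of A8 and hydrogen on A5, B4, D4 and E4 | COc1cccc(Oc2c(OC)cccc2Oc2c(OC)cc(Oc3c(OC)cccc3Oc3c(OC)cccc3OC)cc2OC)c1
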